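**Strategy.** The route rests on one disconnection: ring B, a furan substituted at C2 (furan-3-ylmethyl) and C4 (terpenoid chain), is cut at its C3–C4 bond. A single operation makes that bond by ring-closing metathesis of a mixed methyl acetal and then aromatises the 2-methoxy-2,5-dihydrofuran through acid-induced loss of methanol. The precursor joins a TBDPS-protected 2-alkylacrolein, grown from (S)-citronellol, to 1-(furan-3-yl)but-3-en-2-ol as a mixed acetal; it offers two terminal alkenes beside an unreactive trisubstituted alkene and furan A. The E-tetronic acid sulfate is then raised at the chain terminus by syn-hydrostannation of an ynoate, copper-mediated acyloxylation, Dieckmann closure and sulfation.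

Key step: step 11

Assumption: the hydrogen sulfate as drawn is taken as the target; it is released from its triethylammonium salt on an acidic resin at 0 °C and would be stored as the sodium salt, because the enol sulfate and both furans are acid-labile.

**Route**

Step 1
Reactants: 1 (S)-citronellol
Product: 2 TBDPS ether of (S)-citronellol
Conditions: TBDPSCl, imidazole, CH2Cl2, 0 °C → rt
Reagents that add atoms: tert-butyl(chloro)diphenylsilane, CC(C)(C)[Si](Cl)(c1ccccc1)c1ccccc1
Why: Imidazole-promoted silylation of a primary alcohol gives an ether that should survive every condition up to step 12 (oxidant, Grignard reagent, aqueous acid, PPTS, ruthenium carbene).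

Step 2
Reactants: 2 TBDPS ether of (S)-citronellol
Product: 3 (2E,6S)-8-(tert-butyldiphenylsilyloxy)-2,6-dimethyloct-2-en-1-ol
Conditions: SeO2 (cat.), t-BuOOH, CH2Cl2, rt; then NaBH4, MeOH, 0 °C
Reagents that add atoms: tert-butyl hydroperoxide, CC(C)(C)OO (oxygen passed on through catalytic SeO2, O=[Se]=O)
Why: Riley-type allylic oxidation (ene reaction, then [2,3]-sigmatropic shift) hydroxylates the methyl group trans to the chain and so fixes the E geometry, and NaBH4 returns any over-oxidised enal to the alcohol.

Step 3
Reactants: 3 (2E,6S)-8-(tert-butyldiphenylsilyloxy)-2,6-dimethyloct-2-en-1-ol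
Product: 4 (2E,6S)-1-bromo-8-(tert-butyldiphenylsilyloxy)-2,6-dimethyloct-2-ene
Conditions: CBr4, PPh3, CH2Cl2, 0 °C
Reagents that add atoms: carbon tetrabromide, BrC(Br)(Br)Br
Why: The Appel reaction converts the primary allylic alcohol into the bromide by SN2 displacement under neutral conditions, without moving the alkene.

Step 4
Reactants: 4 (2E,6S)-1-bromo-8-(tert-butyldiphenylsilyloxy)-2,6-dimethyloct-2-ene; 5 2-(3-chloropropyl)-1,3-dioxolane
Product: 7 TBDPS ether of (3S,6E)-11-(1,3-dioxolan-2-yl)-3,7-dimethylundec-6-en-1-ol, via Grignard reagent 6 (not isolated)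
Conditions: 5, Mg, THF, reflux; then 4, Li2CuCl4 (cat.), THF, −20 → 0 °C
Reagents that add atoms: none
Why: Copper-catalysed sp3–sp3 cross-coupling of an alkyl Grignard reagent with a primary allylic bromide should occur at the bromide-bearing carbon with retention of the E alkene, and the dioxolane is inert to the organometallic.

Step 5
Reactants: 7 TBDPS ether of (3S,6E)-11-(1,3-dioxolan-2-yl)-3,7-dimethylundec-6-en-1-ol
Product: 8 (6E,10S)-12-(tert-butyldiphenylsilyloxy)-6,10-dimethyldodec-6-enal
Conditions: 1 M aq. HCl–THF (1:2), rt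
Reagents that add atoms: water, O
Why: Acid-catalysed acetal hydrolysis frees the aldehyde under conditions that a primary TBDPS ether and the trisubstituted alkene tolerate.

Step 6
Reactants: 8 (6E,10S)-12-(tert-butyldiphenylsilyloxy)-6,10-dimethyldodec-6-enal
Product: 9 (6E,10S)-12-(tert-butyldiphenylsilyloxy)-6,10-dimethyl-2-methylidenedodec-6-enal
Conditions: 37 % aq. CH2O, pyrrolidine (10 mol %), EtCO2H (10 mol %), i-PrOH, 45 °C
Reagents that add atoms: formaldehyde, C=O
Why: Amine/acid-catalysed Mannich-type α-methylenation (enamine addition to the iminium ion of formaldehyde, then elimination of the amine) turns the linear aldehyde into the 2-alkylacrolein.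

Step 7
Reactants: 9 (6E,10S)-12-(tert-butyldiphenylsilyloxy)-6,10-dimethyl-2-methylidenedodec-6-enal
Product: 10 dimethyl acetal of 9
Conditions: HC(OMe)3, MeOH, PPTS (cat.), rt
Reagents that add atoms: trimethyl orthoformate, COC(OC)OC; methanol, CO
Why: Acid-catalysed acetalisation with the orthoformate as water scavenger proceeds by 1,2-addition at the carbonyl, which under this mild catalysis should outrun conjugate addition to the α-substituted enal.

Step 8
Reactants: 11 3-bromofuran; 12 epichlorohydrin (racemic)
Product: 14 1-chloro-3-(furan-3-yl)propan-2-ol (racemic), via 3-furyllithium 13 (not isolated)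
Conditions: n-BuLi, THF, −78 °C; then 12, BF3·OEt2, −78 °C
Reagents that add atoms: none
Why: Bromine–lithium exchange followed by BF3-assisted epoxide opening at the unsubstituted oxirane carbon sets the CH2 link from a ring-centred anion, avoiding a furan-3-ylmethyl carbanion that can react through ring C2.

Step 9
Reactants: 14 1-chloro-3-(furan-3-yl)propan-2-ol
Product: 16 1-(furan-3-yl)but-3-en-2-ol (racemic), via 2-(furan-3-ylmethyl)oxirane 15 (not isolated)
Conditions: Me3SI (4 equiv), n-BuLi (3.8 equiv), THF, −10 °C → rt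
Reagents that add atoms: trimethylsulfonium iodide, C[S+](C)C.[I-]
Why: The sulfonium ylide closes the chlorohydrin to the epoxide, opens it at the terminal carbon and, after a second deprotonation, expels dimethyl sulfide (one-carbon homologation of an epoxide to an allylic alcohol); the carbinol centre is left racemic because step 11 destroys it.

Step 10
Reactants: 10 dimethyl acetal of 9; 16 1-(furan-3-yl)but-3-en-2-ol
Product: 17 mixed methyl acetal of 9 with 16 (mixture at the acetal and carbinol carbons)
Conditions: 16 (1.5 equiv), PPTS (5 mol %), toluene, 40 °C, reduced pressure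
Reagents that add atoms: none
Why: Acid-catalysed transacetalisation is driven by removal of methanol, and a second exchange should be slow because a secondary alkoxy group next to the 1,1-disubstituted alkene crowds the acetal carbon.

Step 11
Reactants: 17 mixed methyl acetal of 9 with 16
Product: 19 TBDPS ether of (3S,6E)-10-[5-(furan-3-ylmethyl)furan-3-yl]-3,7-dimethyldec-6-en-1-ol, via 2-methoxy-2,5-dihydrofuran 18 (not isolated)
Conditions: second-generation Grubbs catalyst RuCl2(=CHPh)(PCy3)(H2IMes) (5 mol %), CH2Cl2 (0.01 M), 40 °C; then PPTS (20 mol %), 40 °C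
Reagents that add atoms: none
Why: The ruthenium benzylidene exchanges onto the monosubstituted vinyl group of the carbinol half, and the new alkylidene engages the tethered 1,1-disubstituted alkene through a ruthenacyclobutane whose cycloreversion releases ethylene and leaves the C3=C4 bond of ring B inside dihydrofuran 18. The closest known reaction type is the furan synthesis by ring-closing metathesis of allylic mixed acetals followed by acid-promoted aromatisation. The five-membered ring is closed by ring-closing metathesis at the endocyclic C3=C4 alkene; the second event closes no ring, since PPTS ionises the acetal to the ring oxocarbenium ion, which loses the proton on the furylmethyl-bearing carbon (C2 of ring B) and thereby methanol. No stereocentre is created, and the acetal and carbinol centres of 17 are both erased, so every stereoisomer of 17 converges on 19. The step needs chemoselectivity for the two terminal alkenes, which substitution secures: the trisubstituted chain alkene and the aromatic furan A are poor metathesis partners, high dilution favours the five-membered closure over cross-metathesis, and the TBDPS ether and the (S)-centre lie far from the reacting sites.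

Step 12
Reactants: 19 TBDPS ether of (3S,6E)-10-[5-(furan-3-ylmethyl)furan-3-yl]-3,7-dimethyldec-6-en-1-ol
Product: 20 (3S,6E)-10-[5-(furan-3-ylmethyl)furan-3-yl]-3,7-dimethyldec-6-en-1-ol
Conditions: Bu4NF, THF, rt
Reagents that add atoms: none
Why: Fluoride-induced desilylation is driven by the Si–F bond and leaves the furans and the alkene untouched.

Step 13
Reactants: 20 (3S,6E)-10-[5-(furan-3-ylmethyl)furan-3-yl]-3,7-dimethyldec-6-en-1-ol
Product: 21 (3S,6E)-10-[5-(furan-3-ylmethyl)furan-3-yl]-3,7-dimethyldec-6-enal
Conditions: Dess–Martin periodinane, CH2Cl2, 0 °C → rt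
Reagents that add atoms: none
Why: Dess–Martin oxidation stops at the aldehyde under near-neutral conditions that electron-rich furans tolerate, and the stereocentre, being β to the carbonyl, cannot epimerise.

Step 14
Reactants: 21 (3S,6E)-10-[5-(furan-3-ylmethyl)furan-3-yl]-3,7-dimethyldec-6-enal
Product: 23 4-[(4E,8S)-4,8-dimethyldec-4-en-9-yn-1-yl]-2-(furan-3-ylmethyl)furan, via enol nonaflate 22 (not isolated)
Conditions: C4F9SO2F, phosphazene base P2-Et, DMF, −30 °C → rt
Reagents that add atoms: none
Why: O-Sulfonylation of the aldehyde enolate followed by base-induced elimination of nonaflate (one-pot aldehyde-to-alkyne conversion through an alkenyl nonaflate) keeps the carbon count, and the alkyne rests as its acetylide, which should protect the adjacent stereocentre from allene isomerisation.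

Step 15
Reactants: 23 4-[(4E,8S)-4,8-dimethyldec-4-en-9-yn-1-yl]-2-(furan-3-ylmethyl)furan
Product: 25 methyl (4S,7E)-11-[5-(furan-3-ylmethyl)furan-3-yl]-4,8-dimethylundec-7-en-2-ynoate, via lithium acetylide 24 (not isolated)
Conditions: n-BuLi (1.0 equiv), THF, −78 °C; then ClCO2Me, −78 → −20 °C
Reagents that add atoms: methyl chloroformate, COC(=O)Cl
Why: Acylation of a lithium acetylide works because the acetylenic C–H is by far the most acidic site at −78 °C, ahead of the furan ring hydrogens.

Step 16
Reactants: 25 methyl (4S,7E)-11-[5-(furan-3-ylmethyl)furan-3-yl]-4,8-dimethylundec-7-en-2-ynoate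
Product: 27 methyl (2E,4S,7E)-11-[5-(furan-3-ylmethyl)furan-3-yl]-2-iodo-4,8-dimethylundeca-2,7-dienoate, via alkenylstannane 26 (not isolated)
Conditions: Bu3SnH, Pd(PPh3)4 (cat.), THF, 0 °C → rt; then I2, CH2Cl2, 0 °C
Reagents that add atoms: iodine, II
Why: Zerovalent palladium delivers tin and hydrogen to the same face of the polarised ynoate with tin at the α-carbon (syn-hydrostannation), so the ester ends up cis to the chain, and iododestannylation then replaces tin with retention.

Step 17
Reactants: 27 methyl (2E,4S,7E)-11-[5-(furan-3-ylmethyl)furan-3-yl]-2-iodo-4,8-dimethylundeca-2,7-dienoate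
Product: 28 methyl (2E,4S,7E)-11-[5-(furan-3-ylmethyl)furan-3-yl]-4,8-dimethyl-2-(propanoyloxy)undeca-2,7-dienoate
Conditions: EtCO2Cs (3 equiv), CuI (1.5 equiv), DMF, 50 °C, dark
Reagents that add atoms: cesium propionate, CCC(=O)[O-].[Cs+]
Why: Ullmann-type C(sp2)–O coupling of the activated alkenyl iodide with the carboxylate on monovalent copper should proceed with retention of alkene geometry, keeping the ester carbon cis to the chain.

Step 18
Reactants: 28 methyl (2E,4S,7E)-11-[5-(furan-3-ylmethyl)furan-3-yl]-4,8-dimethyl-2-(propanoyloxy)undeca-2,7-dienoate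
Product: 29 (5E)-5-{(2S,5E)-9-[5-(furan-3-ylmethyl)furan-3-yl]-2,6-dimethylnon-5-en-1-ylidene}-4-hydroxy-3-methylfuran-2(5H)-one
Conditions: LiN(SiMe3)2 (2.2 equiv), THF, −78 → 0 °C; then 1 M HCl, 0 °C
Reagents that add atoms: none
Why: In this Dieckmann condensation the propionate enolate attacks the neighbouring methyl ester (5-exo-trig) and expels methoxide to give the stable tetronate anion, without touching the exocyclic alkene, so its E geometry and the adjacent (S)-centre are carried over.

Step 19
Reactants: 29 (5E)-5-{(2S,5E)-9-[5-(furan-3-ylmethyl)furan-3-yl]-2,6-dimethylnon-5-en-1-ylidene}-4-hydroxy-3-methylfuran-2(5H)-one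
Product: 31 hydrogen sulfate ester of the 4-hydroxyl of 29 (target), via triethylammonium sulfate 30 (not isolated)
Conditions: SO3·NEt3, DMF, 0 °C → rt; then sulfonic acid resin (H+ form), MeCN–H2O, 0 °C
Reagents that add atoms: sulfur trioxide–triethylamine complex, CC[N+](CC)(CC)S(=O)(=O)[O-]
Why: O-Sulfation of the acidic 4-hydroxyl by the trialkylamine–SO3 complex should be fast at 0 °C, where this mild complex does not sulfonate the furan rings, and proton exchange on the resin then releases the hydrogen sulfate.

**Compound list**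

1 | (S)-citronellol, (3S)-3,7-dimethyloct-6-en-1-ol | OCC[C@@H](C)CCC=C(C)C | starting material
2 | TBDPS ether of (S)-citronellol | CC(C)(C)[Si](c1ccccc1)(c1ccccc1)OCC[C@@H](C)CCC=C(C)C | intermediate
3 | (2E,6S)-8-(tert-butyldiphenylsilyloxy)-2,6-dimethyloct-2-en-1-ol | CC(C)(C)[Si](c1ccccc1)(c1ccccc1)OCC[C@@H](C)CC/C=C(\C)CO | intermediate
4 | (2E,6S)-1-bromo-8-(tert-butyldiphenylsilyloxy)-2,6-dimethyloct-2-ene | CC(C)(C)[Si](c1ccccc1)(c1ccccc1)OCC[C@@H](C)CC/C=C(\C)CBr | intermediate
5 | 2-(3-chloropropyl)-1,3-dioxolane | ClCCCC1OCCO1 | starting material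
6 | [3-(1,3-dioxolan-2-yl)propyl]magnesium chloride (not isolated) | Cl[Mg]CCCC1OCCO1 | intermediate
7 | TBDPS ether of (3S,6E)-11-(1,3-dioxolan-2-yl)-3,7-dimethylundec-6-en-1-ol | CC(C)(C)[Si](c1ccccc1)(c1ccccc1)OCC[C@@H](C)CC/C=C(\C)CCCCC1OCCO1 | intermediate
8 | (6E,10S)-12-(tert-butyldiphenylsilyloxy)-6,10-dimethyldodec-6-enal | CC(C)(C)[Si](c1ccccc1)(c1ccccc1)OCC[C@@H](C)CC/C=C(\C)CCCCC=O | intermediate
9 | (6E,10S)-12-(tert-butyldiphenylsilyloxy)-6,10-dimethyl-2-methylidenedodec-6-enal | CC(C)(C)[Si](c1ccccc1)(c1ccccc1)OCC[C@@H](C)CC/C=C(\C)CCCC(=C)C=O | intermediate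
10 | dimethyl acetal of 9 | CC(C)(C)[Si](c1ccccc1)(c1ccccc1)OCC[C@@H](C)CC/C=C(\C)CCCC(=C)C(OC)OC | intermediate
11 | 3-bromofuran | Brc1ccoc1 | starting material
12 | epichlorohydrin (racemic) | ClCC1CO1 | starting material
13 | 3-furyllithium (not isolated) | [Li]c1ccoc1 | intermediate
14 | 1-chloro-3-(furan-3-yl)propan-2-ol (racemic) | OC(CCl)Cc1ccoc1 | intermediate
15 | 2-(furan-3-ylmethyl)oxirane (racemic, not isolated) | C(c1ccoc1)C1CO1 | intermediate
16 | 1-(furan-3-yl)but-3-en-2-ol (racemic) | C=CC(O)Cc1ccoc1 | intermediate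
17 | mixed methyl acetal of 9 with 16 (mixture at the acetal and carbinol carbons) | CC(C)(C)[Si](c1ccccc1)(c1ccccc1)OCC[C@@H](C)CC/C=C(\C)CCCC(=C)C(OC)OC(Cc1ccoc1)C=C | intermediate
18 | TBDPS ether of (3S,6E)-10-[5-(furan-3-ylmethyl)-2-methoxy-2,5-dihydrofuran-3-yl]-3,7-dimethyldec-6-en-1-ol (mixture at ring C2 and C5, not isolated) | CC(C)(C)[Si](c1ccccc1)(c1ccccc1)OCC[C@@H](C)CC/C=C(\C)CCCC1=CC(Cc2ccoc2)OC1OC | intermediate
19 | TBDPS ether of (3S,6E)-10-[5-(furan-3-ylmethyl)furan-3-yl]-3,7-dimethyldec-6-en-1-ol | CC(C)(C)[Si](c1ccccc1)(c1ccccc1)OCC[C@@H](C)CC/C=C(\C)CCCc1coc(Cc2ccoc2)c1 | intermediate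
20 | (3S,6E)-10-[5-(furan-3-ylmethyl)furan-3-yl]-3,7-dimethyldec-6-en-1-ol | OCC[C@@H](C)CC/C=C(\C)CCCc1coc(Cc2ccoc2)c1 | intermediate
21 | (3S,6E)-10-[5-(furan-3-ylmethyl)furan-3-yl]-3,7-dimethyldec-6-enal | O=CC[C@@H](C)CC/C=C(\C)CCCc1coc(Cc2ccoc2)c1 | intermediate
22 | enol nonaflate of 21 (E/Z mixture at the new alkene, not isolated) | O=S(=O)(OC=C[C@@H](C)CC/C=C(\C)CCCc1coc(Cc2ccoc2)c1)C(F)(F)C(F)(F)C(F)(F)C(F)(F)F | intermediate
23 | 4-[(4E,8S)-4,8-dimethyldec-4-en-9-yn-1-yl]-2-(furan-3-ylmethyl)furan | C#C[C@@H](C)CC/C=C(\C)CCCc1coc(Cc2ccoc2)c1 | intermediate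
24 | lithium acetylide of 23 (not isolated) | [Li]C#C[C@@H](C)CC/C=C(\C)CCCc1coc(Cc2ccoc2)c1 | intermediate
25 | methyl (4S,7E)-11-[5-(furan-3-ylmethyl)furan-3-yl]-4,8-dimethylundec-7-en-2-ynoate | COC(=O)C#C[C@@H](C)CC/C=C(\C)CCCc1coc(Cc2ccoc2)c1 | intermediate
26 | methyl (2E,4S,7E)-11-[5-(furan-3-ylmethyl)furan-3-yl]-4,8-dimethyl-2-(tributylstannyl)undeca-2,7-dienoate (ester cis to the chain, not isolated) | COC(=O)/C(=C\[C@@H](C)CC/C=C(\C)CCCc1coc(Cc2ccoc2)c1)[Sn](CCCC)(CCCC)CCCC | intermediate
27 | methyl (2E,4S,7E)-11-[5-(furan-3-ylmethyl)furan-3-yl]-2-iodo-4,8-dimethylundeca-2,7-dienoate | COC(=O)/C(I)=C\[C@@H](C)CC/C=C(\C)CCCc1coc(Cc2ccoc2)c1 | intermediate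
28 | methyl (2E,4S,7E)-11-[5-(furan-3-ylmethyl)furan-3-yl]-4,8-dimethyl-2-(propanoyloxy)undeca-2,7-dienoate | COC(=O)/C(OC(=O)CC)=C\[C@@H](C)CC/C=C(\C)CCCc1coc(Cc2ccoc2)c1 | intermediate
29 | (5E)-5-{(2S,5E)-9-[5-(furan-3-ylmethyl)furan-3-yl]-2,6-dimethylnon-5-en-1-ylidene}-4-hydroxy-3-methylfuran-2(5H)-one | CC1=C(O)/C(=C\[C@@H](C)CC/C=C(\C)CCCc2coc(Cc3ccoc3)c2)OC1=O | intermediate
30 | triethylammonium salt of the 4-O-sulfate of 29 (not isolated) | CC1=C(OS(=O)(=O)[O-])/C(=C\[C@@H](C)CC/C=C(\C)CCCc2coc(Cc3ccoc3)c2)OC1=O.CC[NH+](CC)CC | intermediate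
31 | CNP0018233.1, hydrogen sulfate ester of the 4-hydroxyl of 29 (5E, 2S, 5E in the side chain) | CC1=C(OS(=O)(=O)O)/C(=C\[C@@H](C)CC/C=C(\C)CCCc2coc(Cc3ccoc3)c2)OC1=O | target

**Step count**

Total step count: 19.
Longest linear sequence: 17 steps from (S)-citronellol (steps 1–7 and 10–19); steps 8–9 make the carbinol partner.

**Three steps most likely to fail**

1. Step 11. The alkylidene formed at the vinyl group may close too slowly onto the hindered 1,1-disubstituted alkene. That would leave time for intermolecular metathesis, for ionisation of the allylic acetal before cyclisation, or for acid-induced decay of the electron-rich bis-furan during aromatisation. Fallback: ring B is not constructed but brought in ready-made and joined by an sp3–sp2 cross-coupling; the fallback sets out from bromide 4 and comes back at 19. Bromide 4 is coupled with CH2=CHMgBr (CuI cat., THF, −30 °C) to the skipped diene, the TBDPS ether of (3S,6E)-3,7-dimethyldeca-6,9-dien-1-ol F1. In parallel, 3-furyllithium 13 is added to commercial 4-bromofuran-2-carbaldehyde (THF, −78 °C) to give (4-bromofuran-2-yl)(furan-3-yl)methanol F2. Ionic hydrogenation (Et3SiH, CF3CO2H, CH2Cl2, −20 °C) should reduce F2 to 4-bromo-2-(furan-3-ylmethyl)furan F3. Hydroboration of F1 with 9-BBN-H at its monosubstituted alkene gives the B-alkyl-9-BBN F4, and Suzuki–Miyaura coupling of F4 with F3 (PdCl2(dppf), Cs2CO3, DMF–THF–H2O, 50 °C) should deliver 19.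

2. Step 17. The alkenyl iodide may be reduced, or may lose its geometry through reversible addition–elimination, before the C–O bond forms, and the coupling may stall at temperatures the furans tolerate. Fallback: the polarity of the coupling is reversed, so the carbon partner is the organotin compound and not the iodide. It sets out from alkenylstannane 26, isolated after the hydrostannation half of step 16 with the iodination left out, and comes back at 28. A Chan–Lam-type oxidative acyloxylation with divalent copper propionate Cu(O2CEt)2 and Et3N in DMSO under air at 40 °C should transfer the propionate to the tin-bearing carbon with retention. No compound outside the list is made (F0).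

3. Step 10. Exchange may run on to the acetal carrying two carbinol units, which would divert the metathesis toward a seven-membered dioxepine, or stop at a statistical mixture that wastes the advanced acetal 10. Fallback: equilibrium exchange is replaced by stoichiometric activation of one methoxy group under base buffering; it sets out from 10 and comes back at 17. Et3SiOTf and 2,4,6-collidine in CH2Cl2 at 0 °C should convert 10 into the N-(1-methoxyalkyl)-2,4,6-trimethylpyridinium triflate F5, which one equivalent of 16 then displaces at 0 °C → rt to give 17.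

**Further compounds**

F1 | step 11 | TBDPS ether of (3S,6E)-3,7-dimethyldeca-6,9-dien-1-ol | CC(C)(C)[Si](c1ccccc1)(c1ccccc1)OCC[C@@H](C)CC/C=C(\C)CC=C
F2 | step 11 | (4-bromofuran-2-yl)(furan-3-yl)methanol (racemic) | OC(c1ccoc1)c1cc(Br)co1
F3 | step 11 | 4-bromo-2-(furan-3-ylmethyl)furan | Brc1coc(Cc2ccoc2)c1
F4 | step 11 | B-alkyl-9-BBN from F1, 9-[(4E,8S)-10-(tert-butyldiphenylsilyloxy)-4,8-dimethyldec-4-en-1-yl]-9-borabicyclo[3.3.1]nonane | CC(C)(C)[Si](c1ccccc1)(c1ccccc1)OCC[C@@H](C)CC/C=C(\C)CCCB1C2CCCC1CCC2
F0 | step 17 | none | none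
F5 | step 10 | N-(1-methoxyalkyl)-2,4,6-trimethylpyridinium triflate from 10 | CC(C)(C)[Si](c1ccccc1)(c1ccccc1)OCC[C@@H](C)CC/C=C(\C)CCCC(=C)C(OC)[n+]1c(C)cc(C)cc1C.[O-]S(=O)(=O)C(F)(F)F
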